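**Retrosynthetic overview**
1. 9 ⇒ 8 (both benzoates installed last) ⇒ 7 (oxirane C1–O–C6 from the C1=C6 alkene, by reagent-controlled epoxidation of the primary allylic alcohol) ⇒ 6 (CH2OH from CO2Me).
2. 6 ⇒ 3 + 4: inverse-electron-demand Diels–Alder reaction of a 2-pyrone with an E-1,2-dioxygenated alkene, then loss of CO2. Bonds C1–C2 and C3–C4 of the carbocycle form together, along with both carbinol stereocentres.
3. Enabling feature: in the six-membered carbocycle, C1, C6, C5 and C4 (oxirane C1–C6 = masked alkene, plus the C4=C5 alkene) are a hidden 1,3-diene whose terminus C1 carries the only carbon branch. C2(OMe)–C3(OBz) is a trans two-carbon unit with one ether and one ester oxygen. This is the pattern left when a donor-biased E-alkene adds across C3/C6 of a 3-carboxylated 2-pyrone ring and the O–C(=O) bridge leaves as CO2.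
4. Ring order: carbocycle first (step 3, passing through a 2-oxabicyclo[2.2.2]octene), oxirane second (step 5). Alkene 3 comes from 2,2-dimethoxyethanol in two steps.

Key step: step 3

Numbering: 7-oxabicyclo[4.1.0]hept-4-ene locants. The target is (1R,2S,3R,6R), with the oxirane oxygen and OMe on one ring face and OBz on the other.
Assumption: the sense of induction in step 3 is taken from the square-planar chelate model of the copper bis(oxazoline) complex; if the opposite sense is found, the (R,R) ligand is used and nothing else changes.

Step 1
Reactants: 1 2,2-dimethoxyethanol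
Product: 2 2,2-dimethoxyethyl benzoate
Conditions: BzCl, Et3N, DMAP (cat.), CH2Cl2, 0 °C to rt
Reagents that add atoms: benzoyl chloride, O=C(Cl)c1ccccc1
Why: DMAP-catalysed O-acylation of a primary alcohol, in which the acetal is inert to the basic medium and no stereocentre is formed.

Step 2
Reactants: 2 2,2-dimethoxyethyl benzoate
Product: 3 (E)-2-methoxyvinyl benzoate
Conditions: TMSOTf, iPr2NEt, CH2Cl2, −20 °C to rt; E/Z separation on SiO2 (1% Et3N)
Reagents that add atoms: none
Why: Silyl-triflate-induced acetal-to-enol-ether elimination (ionisation of one methoxy group to the oxocarbenium ion, then deprotonation by the hindered amine) is not expected to be stereoselective, so the E isomer (larger vicinal alkene coupling) is separated and carried on alone, because its geometry becomes the trans C2/C3 relation of the target.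

Step 3
Reactants: 3 (E)-2-methoxyvinyl benzoate; 4 methyl 2-oxo-2H-pyran-3-carboxylate
Product: 6 methyl (5R,6R)-5-(benzoyloxy)-6-methoxycyclohexa-1,3-diene-1-carboxylate, via bicyclic lactone 5 (not isolated)
Conditions: Cu(OTf)2 (10 mol %), 2,2'-isopropylidenebis[(4S)-4-tert-butyl-2-oxazoline] (11 mol %), 4 Å MS, CH2Cl2, 0 °C to rt; short SiO2 plug; then toluene (base-washed glass), 100 °C (−CO2)
Reagents that add atoms: none
Why: The pyrone binds the divalent copper centre through its lactone and ester carbonyl oxygens, which lowers its LUMO, and 3 adds across pyrone C3 and C6 in a concerted, asynchronous inverse-electron-demand Diels–Alder reaction to give lactone 5, which on heating loses CO2 by retro-[4+2] and leaves diene 6. The closest known reaction type is the chiral-Lewis-acid-catalysed cycloaddition of 3-carboalkoxy-2-pyrones with vinyl ethers and with cyclic 1,2-dioxygenated alkenes, followed by CO2 extrusion to arene dihydrodiol derivatives. The carbocycle is closed by an intermolecular suprafacial/suprafacial [4+2] event (both C–C bonds at once, first within the 2-oxabicyclo[2.2.2]octene), so no chain-cyclisation mode applies. The trans relation of C5 and C6 is copied stereospecifically from the E geometry of 3, and the absolute configuration follows from attack on the pyrone face left open by the tert-butyl group of the (S,S) ligand with OMe endo. Because the bridgeheads return to sp2, OMe-endo and OMe-exo adducts from the same pyrone face would end as opposite enantiomers of 6, so endo/exo control matters as much as facial control; it is secured by the strong endo preference of the alkoxy donor (oxocarbenium-like carbon held over the developing dienolate), which forces the benzoate exo. Regiochemistry is secured by the ether/ester pair: the stronger donor OMe makes the benzoyloxy-bearing carbon the nucleophilic terminus, which bonds to the most electrophilic pyrone carbon C6, so OMe ends next to the ester-bearing carbon.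

Step 4
Reactants: 6 methyl (5R,6R)-5-(benzoyloxy)-6-methoxycyclohexa-1,3-diene-1-carboxylate
Product: 7 (1R,6R)-5-(hydroxymethyl)-6-methoxycyclohexa-2,4-dien-1-ol
Conditions: iBu2AlH (5 equiv), CH2Cl2, −78 °C; aq. potassium sodium tartrate
Reagents that add atoms: none
Why: Exhaustive 1,2-reduction of both esters by the aluminium hydride (no conjugate reduction of the dienoate) is accepted because both oxygens are benzoylated together in step 6, while the two stereocentres are untouched and the cold, non-acidic work-up should avoid aromatisation.

Step 5
Reactants: 7 (1R,6R)-5-(hydroxymethyl)-6-methoxycyclohexa-2,4-dien-1-ol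
Product: 8 (1R,2S,3R,6R)-1-(hydroxymethyl)-2-methoxy-7-oxabicyclo[4.1.0]hept-4-en-3-ol
Conditions: Ti(OiPr)4 (20 mol %), D-(−)-diisopropyl tartrate (24 mol %), tBuOOH (1.1 equiv, decane), 4 Å MS, CH2Cl2, −25 °C
Reagents that add atoms: tert-butyl hydroperoxide, CC(C)(C)OO
Why: In the Sharpless asymmetric epoxidation only the primary allylic alkoxide fits the titanium tartrate template, so oxygen goes to the trisubstituted alkene bearing CH2OH rather than to the alkene next to the ring carbinol (cyclohexenols are very slow substrates), and the D-(−)-tartrate, which turns (E)-hex-2-en-1-ol into its (2R,3R)-epoxide, delivers it to the face syn to OMe, setting C1 and C6 under reagent control.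

Step 6
Reactants: 8 (1R,2S,3R,6R)-1-(hydroxymethyl)-2-methoxy-7-oxabicyclo[4.1.0]hept-4-en-3-ol
Product: 9 [(1R,2S,3R,6R)-3-(benzoyloxy)-2-methoxy-7-oxabicyclo[4.1.0]hept-4-en-1-yl]methyl benzoate
Conditions: Bz2O (3 equiv), Et3N, DMAP (cat.), CH2Cl2, 0 °C to rt
Reagents that add atoms: benzoic anhydride, O=C(OC(=O)c1ccccc1)c1ccccc1
Why: DMAP-catalysed acylation of the primary and the secondary alcohol with the anhydride is chloride-free, so the vinyl oxirane should not open to a chlorohydrin, and no stereocentre is touched.

**Compound list**
1 | 2,2-dimethoxyethanol | COC(CO)OC | starting material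
2 | 2,2-dimethoxyethyl benzoate | COC(COC(=O)c1ccccc1)OC | intermediate
3 | (E)-2-methoxyvinyl benzoate | CO/C=C/OC(=O)c1ccccc1 | intermediate
4 | methyl 2-oxo-2H-pyran-3-carboxylate | COC(=O)c1cccoc1=O | starting material
5 | methyl (1R,4S,7R,8R)-7-(benzoyloxy)-8-methoxy-3-oxo-2-oxabicyclo[2.2.2]oct-5-ene-4-carboxylate (OMe syn to the C5=C6 bridge, OBz syn to the lactone bridge) | COC(=O)[C@@]12C=C[C@@H](OC1=O)[C@@H](OC(=O)c1ccccc1)[C@@H]2OC | intermediate
6 | methyl (5R,6R)-5-(benzoyloxy)-6-methoxycyclohexa-1,3-diene-1-carboxylate | CO[C@H]1[C@H](OC(=O)c2ccccc2)C=CC=C1C(=O)OC | intermediate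
7 | (1R,6R)-5-(hydroxymethyl)-6-methoxycyclohexa-2,4-dien-1-ol | CO[C@H]1[C@H](O)C=CC=C1CO | intermediate
8 | (1R,2S,3R,6R)-1-(hydroxymethyl)-2-methoxy-7-oxabicyclo[4.1.0]hept-4-en-3-ol | CO[C@H]1[C@H](O)C=C[C@H]2O[C@]21CO | intermediate
9 | [(1R,2S,3R,6R)-3-(benzoyloxy)-2-methoxy-7-oxabicyclo[4.1.0]hept-4-en-1-yl]methyl benzoate | CO[C@H]1[C@H](OC(=O)c2ccccc2)C=C[C@H]2O[C@]21COC(=O)c1ccccc1 | target

Total step count: 6. Longest linear sequence: 6 (steps 1 to 6; 4 is bought).

**Steps most likely to fail**

Step 3 (key step).
- What may go wrong: the cycloaddition may be slow because the benzoyloxy group lowers the nucleophilicity of the enol ether. Leakage through the OMe-exo mode would lower the enantiomeric purity once CO2 is lost. Methanol or benzoic acid may be lost (aromatisation) during heating.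
- Fallback: absolute control is moved from the cycloaddition to the epoxidation. It sets out from 3 and 4, which are heated without catalyst (toluene, sealed tube, 110 °C; thermal inverse-electron-demand Diels–Alder reaction with CO2 loss in the same flask). Through 5 and its mirror image, the (1S,4R,7S,8S) bicyclic lactone F1, this should give racemic material made of 6 and the (5S,6S) diene ester F2. Reduction as in step 4 gives 7 and the (1S,6S) dienyl diol F3. The epoxidation of step 5 then attacks both enantiomers from the same tartrate-chosen face, so 7 gives 8 and F3 gives the anti epoxy diol F4 (oxirane and OMe on opposite faces). These two are diastereomers and are separated by chromatography. The route is rejoined at 8.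

Step 5.
- What may go wrong: facial selectivity may be poor if reagent and substrate preferences are mismatched. The free ring carbinol may bind to titanium. The Lewis acid may open the vinyl oxirane.
- Fallback: the directed epoxidation is given up. It sets out from 7, which is benzoylated first (Bz2O, Et3N, DMAP) to the diene dibenzoate F5. This is epoxidised with buffered mCPBA (NaHCO3, CH2Cl2, 0 °C) at the more substituted alkene. The two ring faces are similarly hindered (OMe on one, OBz on the other), so both oxirane diastereomers are expected, and the syn isomer is isolated by chromatography. The route is rejoined at 9.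

Step 2.
- What may go wrong: the elimination may run mainly to the Z alkene (cis preference of 1,2-dioxygenated alkenes). The E/Z separation may be incomplete. The enol ether may hydrolyse on silica.
- Fallback: the Z isomer is used and C3 is corrected at the end. It sets out from 2, whose elimination also gives (Z)-2-methoxyvinyl benzoate F6. Under the conditions of step 3, F6 should react with 4 with both oxygens endo, the closest analogue of the known cyclic cis-dioxygenated dienophiles. This gives the cis bicyclic lactone F7 and, after CO2 loss, the cis diene ester F8. Treatment with iBu2AlH gives the cis dienyl diol F9, and epoxidation as in step 5 gives the all-syn epoxy diol F10. A double Mitsunobu reaction (PPh3, DIAD, BzOH, THF, 0 °C) then esterifies the primary alcohol and inverts the allylic carbinol C3. The attacked face is free because oxirane oxygen, OMe and OH all lie on the other face. The route is rejoined at 9.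

**Further compounds**
F1 | step 3 | methyl (1S,4R,7S,8S)-7-(benzoyloxy)-8-methoxy-3-oxo-2-oxabicyclo[2.2.2]oct-5-ene-4-carboxylate | COC(=O)[C@]12C=C[C@H](OC1=O)[C@H](OC(=O)c1ccccc1)[C@H]2OC
F2 | step 3 | methyl (5S,6S)-5-(benzoyloxy)-6-methoxycyclohexa-1,3-diene-1-carboxylate | CO[C@@H]1[C@@H](OC(=O)c2ccccc2)C=CC=C1C(=O)OC
F3 | step 3 | (1S,6S)-5-(hydroxymethyl)-6-methoxycyclohexa-2,4-dien-1-ol | CO[C@@H]1[C@@H](O)C=CC=C1CO
F4 | step 3 | (1R,2R,3S,6R)-1-(hydroxymethyl)-2-methoxy-7-oxabicyclo[4.1.0]hept-4-en-3-ol | CO[C@@H]1[C@@H](O)C=C[C@H]2O[C@]21CO
F5 | step 5 | [(5R,6R)-5-(benzoyloxy)-6-methoxycyclohexa-1,3-dien-1-yl]methyl benzoate | CO[C@H]1[C@H](OC(=O)c2ccccc2)C=CC=C1COC(=O)c1ccccc1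
F6 | step 2 | (Z)-2-methoxyvinyl benzoate | CO/C=C\OC(=O)c1ccccc1
F7 | step 2 | methyl (1R,4S,7S,8R)-7-(benzoyloxy)-8-methoxy-3-oxo-2-oxabicyclo[2.2.2]oct-5-ene-4-carboxylate | COC(=O)[C@@]12C=C[C@@H](OC1=O)[C@H](OC(=O)c1ccccc1)[C@@H]2OC
F8 | step 2 | methyl (5S,6R)-5-(benzoyloxy)-6-methoxycyclohexa-1,3-diene-1-carboxylate | CO[C@H]1[C@@H](OC(=O)c2ccccc2)C=CC=C1C(=O)OC
F9 | step 2 | (1S,6R)-5-(hydroxymethyl)-6-methoxycyclohexa-2,4-dien-1-ol | CO[C@H]1[C@@H](O)C=CC=C1CO
F10 | step 2 | (1R,2S,3S,6R)-1-(hydroxymethyl)-2-methoxy-7-oxabicyclo[4.1.0]hept-4-en-3-ol | CO[C@H]1[C@@H](O)C=C[C@H]2O[C@]21CO
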